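**Strategy.** Ring A is disconnected across C1–C10 and C4–C5 (drimane numbering): the C3 oxygen beside the C4 gem-dimethyl group, three bonds from the C5–C10 ring fusion, is the retron of a 2-silyloxydiene cycloaddition. A catalytic enantioselective Diels–Alder reaction between 4-methyl-3-silyloxypenta-1,3-diene (C1–C4) and an acyclic (E)-α-methyl dienone (C5=C10) forms both bonds at once and transcribes the E geometry into the trans C5–H/C10–CH3 ring fusion. The precursor is a monocycle, not a decalin: ring B is closed afterwards by metathesis between the C5 styryl group and a vinyl ketone grown from the C9 acetyl group; oxa-Michael addition of umbelliferone, methylenation and C3 reduction finish the route.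

Key step: step 3

Remarks on the chemistry:
- Numbering: ring A = C1–C5 and C10, ring B = C5–C10, C11 on C9, C12 on C8; β is the face of the C10 methyl group, α the opposite face.
- Assumption: 4-methylpent-1-en-3-one (1) and the ylide 4 are taken as catalogue compounds.
- The oxazaborolidine enantiomer that gives the (10S) series drawn from ketone 5 (or, in the fallback, from enal F1) is not assigned in advance; in each case the first run settles the choice and nothing else changes.

Step 1
Reactants: 1 4-methylpent-1-en-3-one (isopropyl vinyl ketone)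
Product: 2 4-methyl-3-(triisopropylsilyloxy)penta-1,3-diene
Conditions: TIPSOTf, Et3N, CH2Cl2, 0 °C → rt
Reagents that add atoms: triisopropylsilyl trifluoromethanesulfonate (TIPSOTf), CC(C)[Si](C(C)C)(C(C)C)OS(=O)(=O)C(F)(F)F
Why: Silyl enol ether formation by soft enolisation; the ketone has a single enolisable position, the isopropyl methine, so only the 2-silyloxydiene with the fully substituted terminus can form.

Step 2
Reactants: 3 (E)-cinnamaldehyde; 4 3-(triphenylphosphoranylidene)butan-2-one
Product: 5 (3E,5E)-3-methyl-6-phenylhexa-3,5-dien-2-one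
Conditions: toluene, 90 °C
Reagents that add atoms: none
Why: Wittig olefination with a stabilised α-branched ylide adds 1,2 to the enal and should give the (E)-trisubstituted alkene, the geometry that later becomes the trans ring fusion.

Step 3
Reactants: 2 4-methyl-3-(triisopropylsilyloxy)penta-1,3-diene; 5 (3E,5E)-3-methyl-6-phenylhexa-3,5-dien-2-one
Product: 6 1-[(1S,6S)-1,5,5-trimethyl-6-[(E)-2-phenylethenyl]-4-(triisopropylsilyloxy)cyclohex-3-en-1-yl]ethan-1-one (acetyl and styryl trans)
Conditions: B-(o-tolyl)oxazaborolidine of α,α-diphenylprolinol (20 mol %, enantiomer chosen for the (1S,6S) configuration of 6), AlBr3 (16 mol %), CH2Cl2, −78 → −20 °C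
Reagents that add atoms: none
Why: The cationic oxazaborolidine–AlBr3 Lewis acid binds the ketone of 5, and diene 2 adds in an asynchronous concerted [4+2] cycloaddition in which its nucleophilic C4 terminus bonds to the β-carbon C5 and C1 to the α-carbon C10; the closest known reaction type is the aluminium Lewis-acid Diels–Alder reaction of this hindered 2-silyloxydiene with α,β-disubstituted enones. Ring A is the only ring closed; it forms by suprafacial addition on both components with the C4–C5 bond leading, and the C2=C3 silyl enol ether that remains is the masked C3 ketone. C10 is set in the absolute sense by the chiral ligand, which blocks one face of the coordinated enone. C5 follows from C10 because the addition is stereospecific: acetyl and styryl, trans on the (E)-alkene, stay trans, which is the trans C5–H/C10–CH3 relationship of the target, and since neither diene terminus carries a stereogenic substituent, endo and exo approach give the same product. The step needs regioselectivity (siloxy carbon 1,4 to the acyl-bearing carbon), secured by the polarity of the siloxydiene and by the fact that the reverse orientation would join two fully substituted carbons. It also needs site selectivity for the α,β over the γ,δ double bond, secured by carbonyl activation and by retention of the styrene conjugation.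

Step 4
Reactants: 6 methyl ketone cycloadduct
Product: 8 1-[(1S,6S)-1,5,5-trimethyl-6-[(E)-2-phenylethenyl]-4-(triisopropylsilyloxy)cyclohex-3-en-1-yl]ethenyl trifluoromethanesulfonate, via potassium enolate 7 (not isolated)
Conditions: KN(SiMe3)2, THF, −78 °C; then PhNTf2, −78 → 0 °C
Reagents that add atoms: N-phenylbis(trifluoromethanesulfonimide) (PhNTf2), O=S(=O)(N(c1ccccc1)S(=O)(=O)C(F)(F)F)C(F)(F)F
Why: Enol triflate formation; the acetyl methyl is the only acidic position (C10 is quaternary), so kinetic deprotonation and O-triflation should give the 1,1-disubstituted vinyl triflate.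

Step 5
Reactants: 8 vinyl triflate
Product: 9 2-[1,5,5-trimethyl-6-[(E)-2-phenylethenyl]-4-(triisopropylsilyloxy)cyclohex-3-en-1-yl]penta-1,4-dien-3-one (ring stereocentres as in 6)
Conditions: Pd(PPh3)4 (5 mol %), LiCl, CO (3 atm), CH2=CHSnBu3, THF, 55 °C
Reagents that add atoms: carbon monoxide, [C-]#[O+]; tributyl(vinyl)stannane, C=C[Sn](CCCC)(CCCC)CCCC
Why: Carbonylative Stille coupling (oxidative addition of the vinyl triflate, CO insertion, vinyl transfer from tin) should give the cross-conjugated divinyl ketone, with CO pressure suppressing direct coupling.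

Step 6
Reactants: 9 divinyl ketone
Product: 10 (4aR,8aS)-5,5,8a-trimethyl-1-methylidene-6-(triisopropylsilyloxy)-4a,5,8,8a-tetrahydronaphthalen-2(1H)-one (trans-fused, 5α-H, 10β-CH3)
Conditions: second-generation Grubbs catalyst (5 mol %), CH2Cl2, 40 °C
Reagents that add atoms: none
Why: Ring-closing metathesis between the styryl group and the unsubstituted vinyl ketone should close six-membered ring B as the C6=C7 enone with loss of styrene; the two chains are trans-diequatorial on ring A, so the trans-decalin forms without strain, and the hindered C9=C11 alkene and the trisubstituted enol ether stay out of the reaction.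

Step 7
Reactants: 10 bicyclic dienone; 11 umbelliferone (7-hydroxy-2H-chromen-2-one)
Product: 12 7-{[(1S,4aR,8aS)-5,5,8a-trimethyl-2-oxo-6-(triisopropylsilyloxy)-1,2,4a,5,8,8a-hexahydronaphthalen-1-yl]methoxy}-2H-chromen-2-one (9α-H, CH2OAr β)
Conditions: Cs2CO3 (0.2 equiv), 11 (1.5 equiv), MeCN, rt
Reagents that add atoms: none
Why: Base-catalysed oxa-Michael addition of the phenoxide to the unhindered exocyclic C11 terminus (not the hindered endocyclic C6), followed by protonation of the enolate at C9 from the α face, anti to the axial C10 methyl, which is also the thermodynamically preferred equatorial epimer.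

Step 8
Reactants: 12 β-aryloxy enone
Product: 13 7-{[(1S,4aR,8aS)-5,5,8a-trimethyl-2-methylidene-6-(triisopropylsilyloxy)-1,2,4a,5,8,8a-hexahydronaphthalen-1-yl]methoxy}-2H-chromen-2-one
Conditions: Zn, CH2Br2, TiCl4, THF/CH2Cl2, 0 °C → rt
Reagents that add atoms: dibromomethane, BrCBr
Why: Non-basic Takai–Lombardo methylenation should convert the enone carbonyl into the exocyclic C8=C12 alkene without enolising C9 (which would expel the aryloxide) and without touching the lactone.

Step 9
Reactants: 13 silyl enol ether
Product: 14 7-{[(1S,4aR,8aS)-5,5,8a-trimethyl-2-methylidene-6-oxo-1,2,4a,5,6,7,8,8a-octahydronaphthalen-1-yl]methoxy}-2H-chromen-2-one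
Conditions: Bu4NF, AcOH, THF, 0 °C
Reagents that add atoms: none
Why: Fluoride-mediated cleavage of the silyl enol ether under acetic acid buffering should release the C3 ketone while the acid-sensitive exocyclic diene and the lactone are left alone.

Step 10
Reactants: 14 C3 ketone
Product: 15 7-{[(1S,4aR,6S,8aS)-6-hydroxy-5,5,8a-trimethyl-2-methylidene-1,2,4a,5,6,7,8,8a-octahydronaphthalen-1-yl]methoxy}-2H-chromen-2-one (target)
Conditions: NaBH4, MeOH/CH2Cl2, −20 → 0 °C
Reagents that add atoms: none
Why: Borohydride reduction of the 4,4-dimethyl 3-ketone of the rigid trans-decalin should occur by axial attack from the α face to give the equatorial 3β-alcohol, and the coumarin lactone is not reduced at this temperature.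

**Compound list**

1 | 4-methylpent-1-en-3-one | C=CC(=O)C(C)C | starting material
2 | 4-methyl-3-(triisopropylsilyloxy)penta-1,3-diene | C=CC(O[Si](C(C)C)(C(C)C)C(C)C)=C(C)C | intermediate
3 | (E)-cinnamaldehyde | O=C/C=C/c1ccccc1 | starting material
4 | 3-(triphenylphosphoranylidene)butan-2-one | CC(=O)C(C)=P(c1ccccc1)(c1ccccc1)c1ccccc1 | starting material
5 | (3E,5E)-3-methyl-6-phenylhexa-3,5-dien-2-one | CC(=O)/C(C)=C/C=C/c1ccccc1 | intermediate
6 | 1-[(1S,6S)-1,5,5-trimethyl-6-[(E)-2-phenylethenyl]-4-(triisopropylsilyloxy)cyclohex-3-en-1-yl]ethan-1-one | c1ccccc1/C=C/[C@H]1C(C)(C)C(O[Si](C(C)C)(C(C)C)C(C)C)=CC[C@]1(C)C(C)=O | intermediate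
7 | potassium enolate of 6 (acetyl methyl deprotonated) | c1ccccc1/C=C/[C@H]1C(C)(C)C(O[Si](C(C)C)(C(C)C)C(C)C)=CC[C@]1(C)C(=C)[O-].[K+] | intermediate (not isolated)
8 | enol triflate of 6 | c1ccccc1/C=C/[C@H]1C(C)(C)C(O[Si](C(C)C)(C(C)C)C(C)C)=CC[C@]1(C)C(=C)OS(=O)(=O)C(F)(F)F | intermediate
9 | divinyl ketone, 2-(cyclohexenyl)penta-1,4-dien-3-one with ring stereocentres as in 6 | c1ccccc1/C=C/[C@H]1C(C)(C)C(O[Si](C(C)C)(C(C)C)C(C)C)=CC[C@]1(C)C(=C)C(=O)C=C | intermediate
10 | (4aR,8aS)-5,5,8a-trimethyl-1-methylidene-6-(triisopropylsilyloxy)-4a,5,8,8a-tetrahydronaphthalen-2(1H)-one | O=C1C=C[C@H]2C(C)(C)C(O[Si](C(C)C)(C(C)C)C(C)C)=CC[C@]2(C)C1=C | intermediate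
11 | umbelliferone (7-hydroxy-2H-chromen-2-one) | Oc1ccc2ccc(=O)oc2c1 | starting material
12 | 7-{[(1S,4aR,8aS)-5,5,8a-trimethyl-2-oxo-6-(triisopropylsilyloxy)-1,2,4a,5,8,8a-hexahydronaphthalen-1-yl]methoxy}-2H-chromen-2-one | O=C1C=C[C@H]2C(C)(C)C(O[Si](C(C)C)(C(C)C)C(C)C)=CC[C@]2(C)[C@H]1COc1ccc2ccc(=O)oc2c1 | intermediate
13 | 7-{[(1S,4aR,8aS)-5,5,8a-trimethyl-2-methylidene-6-(triisopropylsilyloxy)-1,2,4a,5,8,8a-hexahydronaphthalen-1-yl]methoxy}-2H-chromen-2-one | C=C1C=C[C@H]2C(C)(C)C(O[Si](C(C)C)(C(C)C)C(C)C)=CC[C@]2(C)[C@H]1COc1ccc2ccc(=O)oc2c1 | intermediate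
14 | 7-{[(1S,4aR,8aS)-5,5,8a-trimethyl-2-methylidene-6-oxo-1,2,4a,5,6,7,8,8a-octahydronaphthalen-1-yl]methoxy}-2H-chromen-2-one | C=C1C=C[C@H]2C(C)(C)C(=O)CC[C@]2(C)[C@H]1COc1ccc2ccc(=O)oc2c1 | intermediate
15 | 7-{[(1S,4aR,6S,8aS)-6-hydroxy-5,5,8a-trimethyl-2-methylidene-1,2,4a,5,6,7,8,8a-octahydronaphthalen-1-yl]methoxy}-2H-chromen-2-one | C=C1C=C[C@H]2C(C)(C)[C@@H](O)CC[C@]2(C)[C@H]1COc1ccc2ccc(=O)oc2c1 | target

**Step count.** Total: 10 steps. Longest linear sequence: 9 steps (step 1 or step 2, then steps 3 to 10).

**Steps most likely to fail**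

1. Step 3. Bond formation between the fully substituted diene terminus and the β-carbon of a ketone-activated, styryl-conjugated dienophile may stall. It may also become stepwise, which would erode the transfer of E geometry into the trans relationship. The chiral Lewis acid may discriminate the enone faces poorly, because an α-methyl ketone offers no formyl or α-C–H contact to organise its binding. The fallback sets out from 2 and 3 and returns at 6. Wittig reaction of 3 with 2-(triphenylphosphoranylidene)propanal (toluene, 80 °C) should give (2E,4E)-2-methyl-5-phenylpenta-2,4-dienal F1, an α-methyl enal, the dienophile class that is more electrophilic and best behaved under oxazaborolidinium catalysis. Cycloaddition of F1 with 2 under the triflimide-activated B-(o-tolyl)oxazaborolidine (enantiomer chosen by trial for the (1S,6S) product; CH2Cl2, −78 °C) should give the aldehyde cycloadduct F2. Addition of MeMgBr (THF, −78 °C) should give the secondary carbinol F3, and Dess–Martin oxidation should return methyl ketone 6.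

2. Step 7. The addition–elimination equilibrium of the acidic phenol may lie on the side of the enone (retro-oxa-Michael), and the exo-methylene dienone may oligomerise under base before it is trapped. The fallback sets out from 10 and returns at 12, forming the C11–O bond through boron. Copper-catalysed conjugate borylation (CuCl, NaOtBu, bisphosphine ligand, bis(pinacolato)diboron, MeOH, THF) should add boron to C11 and give the β-boryl ketone F4, with C9 protonated from the α face. Oxidation with NaBO3 should give the β-hydroxy ketone F5. Mitsunobu etherification of the primary alcohol with 11 (PPh3, diisopropyl azodicarboxylate, THF, 0 °C) should give 12.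

3. Step 8. The Lewis-acidic titanium–zinc reagent may enolise C9 and trigger β-elimination of the aryloxide, or it may cleave the silyl enol ether and then methylenate C3. The fallback sets out from 12 and returns at 13 by a Peterson olefination, which separates addition from elimination. Me3SiCH2MgCl with CeCl3 (THF, −78 °C) should add 1,2 to the enone faster than to the lactone and give the β-hydroxysilane F6. KH (THF, 0 °C) should then eliminate it regiospecifically toward the silyl-bearing carbon to give diene 13.

**Further compounds**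

F1 | step 3 | (2E,4E)-2-methyl-5-phenylpenta-2,4-dienal | O=C/C(C)=C/C=C/c1ccccc1
F2 | step 3 | aldehyde cycloadduct, (1S,6S)-1,5,5-trimethyl-6-[(E)-2-phenylethenyl]-4-(triisopropylsilyloxy)cyclohex-3-ene-1-carbaldehyde | c1ccccc1/C=C/[C@H]1C(C)(C)C(O[Si](C(C)C)(C(C)C)C(C)C)=CC[C@]1(C)C=O
F3 | step 3 | secondary carbinol, 1-(cyclohexenyl)ethan-1-ol with ring as in 6, carbinol epimers | c1ccccc1/C=C/[C@H]1C(C)(C)C(O[Si](C(C)C)(C(C)C)C(C)C)=CC[C@]1(C)C(C)O
F4 | step 7 | β-boryl ketone (C11 pinacolboronate of the ring B enone) | O=C1C=C[C@H]2C(C)(C)C(O[Si](C(C)C)(C(C)C)C(C)C)=CC[C@]2(C)[C@H]1CB1OC(C)(C)C(C)(C)O1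
F5 | step 7 | β-hydroxy ketone (C11 primary alcohol) | O=C1C=C[C@H]2C(C)(C)C(O[Si](C(C)C)(C(C)C)C(C)C)=CC[C@]2(C)[C@H]1CO
F6 | step 8 | β-hydroxysilane (C8 tertiary alcohol bearing CH2SiMe3, C8 epimers) | C[Si](C)(C)CC1(O)C=C[C@H]2C(C)(C)C(O[Si](C(C)C)(C(C)C)C(C)C)=CC[C@]2(C)[C@H]1COc1ccc2ccc(=O)oc2c1
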